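The earlier runs and the new flask come from a simulation from invented constants; noise was put on by code.

How long do I wait for most target in the flask, and how much is there then?

| flask | starting material | protic impurity | remark | time |
|---|---|---|---|---|
| eta | 1 M | 0.60 M | run made earlier |  |
| gamma | 1.5 M | 0.60 M | run made earlier |  |
| flask | 2.0 M | 0.600 M |  | 15 d |

| run | time / d | target / % |
|---|---|---|
| eta | 0.333 | 15.1 |
| eta | 1.04 | 17.5 |
| eta | 4.00 | 12.4 |
| eta | 12.0 | 11.0 |
| gamma | 0.333 | 15.1 |
| gamma | 1.04 | 20.2 |
| gamma | 4.00 | 16.3 |
| gamma | 12.0 | 15.4 |

(scatter of a reading: 1 percentage point)

1. time, not beyond 15 d, at which the flask holds most target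
2. the amount of target, in percent of the starting material charged, at that time



In the eta and gamma runs the target curve starts steeply. Both runs read 15.1% at 0.333 d, so the average first slope is 0.453 d⁻¹ as a share of the charge. Both runs show their highest reading at 1.04 d, then fall towards a near-level by 12.0 d.

I reckon that level first. I suppose each protic impurity spends one starting material, so the spared share of a charge is one minus impurity over starting material. Dividing the last reading by that share gives the level per spared share:

eta: 27.5%

gamma: 25.7%

mean: 26.6%

The two lie close, so I use the mean. The flask spares 70.0%, so:

level = 18.6%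

The top reading rises with the spared share, so I extend the line through the two runs:

peak = 21.5%

That stands above the level, so I commit to the early top, near 1.04 d.

The forecast, higher than my peak, says 23.5% at 1.3 d, on the ground that “The peak percentage rises with charge”.

The flask gives 22.1% at 1.29 d.

    target ⇌ isomer of the product A (K = 1.73, k = 5.21 × 10⁻⁴ min⁻¹)
    starting material ⇌ target (K = 1.10, k = 5.22 × 10⁻⁴ min⁻¹)
    isomer of the product A ⇌ isomer of the product B (K = 0.110, k = 5.67 × 10⁻⁴ min⁻¹)
    starting material + protic impurity → quenched substrate (k = 0.00189 M⁻¹ min⁻¹)

Up to 1.29 d in the flask, protic impurity turns starting material into quenched substrate, which stands at 29.3% with 2.47% of the impurity's charge left, while target passes on to isomer of the product A, at 12.5%. In the flask, protic impurity is the limiting reagent of that quench, with 0% left at 15.0 d; quenched substrate ends at 30.0% and target at 18.3%, against my 18.6%. In the neighbour flask with 1.5 M of protic impurity, the level per spared share gives 6.65%, and target there stands at 6.54% at 15.0 d.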